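**Retrosynthetic overview**
1. Numbering: each half is a 3-methylquinolizidin-2-one (N5; C1–C4 and C10 in ring A, C6–C10 in ring B); C1 of one half is tied to C9 of the other by (CH2)5, twice, giving the 16-membered ring.
2. Last disconnection: both C1–C10 bonds, by a transannular double Mannich reaction of a bis-iminium made by partial reduction of a 24-membered diketo bis-lactam; this step sets all eight stereocentres under thermodynamic control.
3. Key disconnection: the two CH2–CH2 bonds β to the ketones, formed together in a head-to-tail radical cyclodimerisation (double Giese addition) of an ω-iodoalkyl vinyl ketone monomer.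
4. Monomer: the N–CH2–CH(CH3)–CO–CH=CH2 arm comes from amidomethylation (formaldehyde plus the silyloxydiene of ethyl vinyl ketone) of 3-(4-iodobutyl)piperidin-2-one, itself from piperidin-2-one and 1,4-diiodobutane.
5. Ring order: ring B (bought as the lactam), then the 24-membered ring (radical step), then both rings A and with them the 16-membered ring (Mannich step).

Assumption: the SMILES is the centrosymmetric meso isomer (1R,3R,9S,10S in one half, 1S,3S,9R,10R in the other), so the target is achiral, only relative configuration has to be controlled, and racemic or stereorandom intermediates are used.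

**Step 1**
Reactants: 1 piperidin-2-one; 2 1,4-diiodobutane
Product: 3 3-(4-iodobutyl)piperidin-2-one (racemic)
Conditions: n-BuLi (2.1 equiv), THF, 0 °C; then cannulated into 2 (4 equiv), THF, −78 → −20 °C; H2O
Reagents that add atoms: none
Why: Alkylation of the N,C-dilithiated lactam (amide dianion alkylation) occurs at the more basic C3 carbanion, the excess diiodide suppresses double alkylation, and the new stereocentre is racemic and is reset in step 5.

**Step 2**
Reactants: 4 pent-1-en-3-one
Product: 5 (Z)-3-(trimethylsilyloxy)penta-1,3-diene
Conditions: TMSOTf (1.1 equiv), Et3N (1.3 equiv), Et2O, 0 °C; distil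
Reagents that add atoms: trimethylsilyl trifluoromethanesulfonate, C[Si](C)(C)OS(=O)(=O)C(F)(F)F
Why: Soft enolisation and O-silylation on the only enolisable side of the enone gives the cross-conjugated 2-silyloxydiene (silyl enol ether formation), and its double-bond geometry is of no consequence later.

**Step 3**
Reactants: 3 3-(4-iodobutyl)piperidin-2-one; 6 formaldehyde (as paraformaldehyde); 5 (Z)-3-(trimethylsilyloxy)penta-1,3-diene
Product: 8 3-(4-iodobutyl)-1-(2-methyl-3-oxopent-4-en-1-yl)piperidin-2-one, via N-chloromethyl lactam 7 (not isolated)
Conditions: (CH2O)n (1.5 equiv), TMSCl (2.5 equiv), CH2Cl2, rt; evaporate; then 5 (1.5 equiv), TMSOTf (5 mol %), CH2Cl2, −78 → −20 °C; aq NaHCO3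
Reagents that add atoms: none
Why: The N-chloromethyl lactam ionises to an N-acyliminium ion that is attacked by the enol-ether carbon of 5 (Mukaiyama–Mannich amidoalkylation), which delivers the vinyl ketone directly, and the methyl-bearing stereocentre is formed unselectively and is epimerisable.

**Step 4**
Reactants: 8 3-(4-iodobutyl)-1-(2-methyl-3-oxopent-4-en-1-yl)piperidin-2-one (two molecules)
Product: 9 24-membered diketo bis-lactam (head-to-tail cyclodimer; stereoisomer mixture)
Conditions: (Me3Si)3SiH (2.4 equiv) and AIBN (0.3 equiv) by syringe pump over 12 h, PhH (8 mM in 8), 80 °C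
Reagents that add atoms: none
Why: Proposed new method: the primary alkyl radical formed by iodine abstraction adds to the vinyl ketone of a second molecule (Giese addition, k about 10^6 M−1 s−1, favoured at 8 mM over hydrogen transfer from the slowly fed silane and over the 12-membered self-closure, which has to bridge N1 and C3 of the piperidinone), and the second radical of the open dimer then closes the nearly strain-free 24-membered ring intramolecularly; the closest known reaction type is the silane- or stannane-mediated radical macrocyclisation of ω-iodoalkyl enones, and no stereocentre is created.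

**Step 5**
Reactants: 9 24-membered diketo bis-lactam
Product: 12 petrosin A, via bis-enamine 10 (not isolated), via bis-iminium diacetate 11 (not isolated)
Conditions: IrCl(CO)(PPh3)2 (2 mol %), (Me2SiH)2O (4 equiv), PhMe, rt, 1 h; then AcOH (10 equiv), MeOH, 60 °C, 48 h; aq NaOH
Reagents that add atoms: none
Why: Iridium-catalysed hydrosilylation reduces the tertiary lactams, which react faster than dialkyl ketones, to enamines, acid converts these to cyclic iminium ions, and a transannular double intramolecular Mannich reaction closes both rings A; because Mannich and retro-Mannich steps, enolisation and iminium–enamine tautomerism are all reversible in warm acetic acid, C1, C3, C9 and C10 of each half settle into the trans-fused quinolizidinone with the C9 chain and C3 methyl equatorial and the C1 chain axial (which avoids the peri clash of two equatorial chains), and the pairing of two enantiomeric halves is meso 12, separated by chromatography from the stereoisomer with like halves.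

**Compound list**
1 | piperidin-2-one | O=C1CCCCN1 | starting material
2 | 1,4-diiodobutane | ICCCCI | starting material
3 | 3-(4-iodobutyl)piperidin-2-one (racemic) | O=C1NCCCC1CCCCI | intermediate
4 | pent-1-en-3-one (ethyl vinyl ketone) | CCC(=O)C=C | starting material
5 | (Z)-3-(trimethylsilyloxy)penta-1,3-diene | C/C=C(\O[Si](C)(C)C)C=C | intermediate
6 | formaldehyde (used as paraformaldehyde) | C=O | starting material
7 | 1-(chloromethyl)-3-(4-iodobutyl)piperidin-2-one (racemic) | O=C1C(CCCCI)CCCN1CCl | intermediate
8 | 3-(4-iodobutyl)-1-(2-methyl-3-oxopent-4-en-1-yl)piperidin-2-one (diastereomer mixture) | C=CC(=O)C(C)CN1CCCC(CCCCI)C1=O | intermediate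
9 | 24-membered diketo bis-lactam: two piperidin-2-one rings, each joined from N1 to C3 of the other through CH2CH(CH3)C(=O)(CH2)6 (stereoisomer mixture) | O=C1N2CCCC1CCCCCCC(=O)C(C)CN3CCCC(CCCCCCC(=O)C(C)C2)C3=O | intermediate
10 | bis-enamine: as 9 with both lactams reduced to 1,4,5,6-tetrahydropyridine rings (N–CH=C) | CC1CN2CCCC(=C2)CCCCCCC(=O)C(C)CN3CCCC(=C3)CCCCCCC1=O | intermediate
11 | bis-iminium diacetate: as 10 with both enamines C-protonated to 2,3,4,5-tetrahydropyridinium rings | CC1C[N+]2=CC(CCC2)CCCCCCC(=O)C(C)C[N+]3=CC(CCC3)CCCCCCC1=O.CC(=O)[O-].CC(=O)[O-] | intermediate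
12 | petrosin A (meso; 1R,3R,9S,10S in one half and 1S,3S,9R,10R in the other) | C[C@@H]1CN2CCC[C@@H]3CCCCC[C@@H]4C(=O)[C@@H](C)CN5CCC[C@@H](CCCCC[C@@H](C1=O)[C@H]32)[C@H]45 | target

**Totals**
Total steps: 5. Longest linear sequence: 4 (steps 1, 3, 4, 5); step 2 is a one-step side branch.

**Steps most likely to fail**

Step 4 (most likely). The 12-membered self-cyclisation of 8, open-chain oligomers and premature reduction of the C–I bond all compete, so a realistic yield of 9 is 20–35 %. The fallback sets out from 1 and 3 and comes back at 9, and builds the ring stepwise so that no molecule holds both a radical precursor and an acceptor until the last closure. Alkylation of dilithiated 1 with 1-bromo-4-chlorobutane gives 3-(4-chlorobutyl)piperidin-2-one F1, and the step 3 protocol converts it into 3-(4-chlorobutyl)-1-(2-methyl-3-oxopent-4-en-1-yl)piperidin-2-one F2, whose C–Cl bond is inert to silyl radicals. An intermolecular Giese addition of the radical from 3 (no acceptor present) to F2 (2 equiv, (Me3Si)3SiH, AIBN, 0.1 M) gives the open-chain keto bis-lactam F3. Amidomethylation of its free N–H with 6 and 5 gives the chloro vinyl ketone F4, NaI in acetone gives the iodo vinyl ketone F5, and an ordinary high-dilution (1–2 mM) radical macrocyclisation of F5 closes the 24-membered ring to 9. The cost is three more steps in the longest line.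

Step 5. The silane may also reduce the ketones, and the enamines may add to the ketones before acid is introduced. In addition, the pairing of the two halves is not controlled, so about half of the cyclised material is expected to be the stereoisomer of 12 with like halves; it is removed by chromatography and can in principle be returned to the same acid equilibration. The fallback sets out from 9 and comes back at 11. Both ketones are protected with ethylene glycol (PPTS, PhH, Dean–Stark) to give the bis(1,3-dioxolane) F6, and the lactams, now the only carbonyl groups, are reduced with the same iridium/silane system or with iBu2AlH at −78 °C to the bis-enamine bis(1,3-dioxolane) F7. Aqueous acetic acid at 60 °C then removes the ketals and protonates the enamines in one operation, giving 11, which cyclises as before.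

Step 3. The vinyl ketone may polymerise, add HCl or react with a second molecule of 5 under the Lewis-acidic conditions. The fallback sets out from 3 and comes back at 8, and builds the arm by conjugate addition instead of amidoalkylation. Base-catalysed aza-Michael addition of 3 to methacrolein (cat. KOtBu, THF, 0 °C) gives the aldehyde F8, addition of CH2=CHMgBr (THF, −78 °C) gives the allylic alcohol F9, and Dess–Martin oxidation gives 8.

**Further compounds**
F1 | step 4 | 3-(4-chlorobutyl)piperidin-2-one | O=C1NCCCC1CCCCCl
F2 | step 4 | 3-(4-chlorobutyl)-1-(2-methyl-3-oxopent-4-en-1-yl)piperidin-2-one | C=CC(=O)C(C)CN1CCCC(CCCCCl)C1=O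
F3 | step 4 | 3-(4-chlorobutyl)-1-[2-methyl-3-oxo-9-(2-oxopiperidin-3-yl)nonyl]piperidin-2-one | O=C1NCCCC1CCCCCCC(=O)C(C)CN1CCCC(CCCCCl)C1=O
F4 | step 4 | 3-(4-chlorobutyl)-1-{2-methyl-9-[1-(2-methyl-3-oxopent-4-en-1-yl)-2-oxopiperidin-3-yl]-3-oxononyl}piperidin-2-one | C=CC(=O)C(C)CN1CCCC(CCCCCCC(=O)C(C)CN2CCCC(CCCCCl)C2=O)C1=O
F5 | step 4 | 3-(4-iodobutyl)-1-{2-methyl-9-[1-(2-methyl-3-oxopent-4-en-1-yl)-2-oxopiperidin-3-yl]-3-oxononyl}piperidin-2-one | C=CC(=O)C(C)CN1CCCC(CCCCCCC(=O)C(C)CN2CCCC(CCCCI)C2=O)C1=O
F6 | step 5 | bis(1,3-dioxolane) of 9 (both ketones protected) | O=C1N2CCCC1CCCCCCC3(OCCO3)C(C)CN4CCCC(CCCCCCC5(OCCO5)C(C)C2)C4=O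
F7 | step 5 | bis-enamine bis(1,3-dioxolane) (both lactams of F6 reduced to N–CH=C) | CC1CN2CCCC(=C2)CCCCCCC3(OCCO3)C(C)CN4CCCC(=C4)CCCCCCC15OCCO5
F8 | step 3 | 3-[3-(4-iodobutyl)-2-oxopiperidin-1-yl]-2-methylpropanal | O=CC(C)CN1CCCC(CCCCI)C1=O
F9 | step 3 | 1-(3-hydroxy-2-methylpent-4-en-1-yl)-3-(4-iodobutyl)piperidin-2-one | C=CC(O)C(C)CN1CCCC(CCCCI)C1=O
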